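## Retrosynthetic overview

1. The furan ring is closed last. Its O1–C2 bond comes from 5-endo-dig hydroalkoxylation of an o-alkynylphenol, made in the same flask by Sonogashira coupling of an iodinated ring A fragment with a ring B arylacetylene. One of the two oxygens flanking the alkyne is silylated, so only the hydroxyl next to the side chain can close.
2. Ring A fragment: phloroglucinol. The (R)-3-methylbut-3-en-2-yl stereocentre is set by a new iridium-catalysed enantioconvergent dehydrative C-allylation, followed by steric mono-silylation and iodination.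
3. Ring B fragment: 3,5-dihydroxybenzaldehyde. The pyran ring of the chroman is closed first, by acid hydroalkoxylation (C–O) of an ortho-prenyl phenol. The second prenyl group follows by bromination and Stille coupling, then CHO is converted to C≡CH.
4. Ring order: pyran ring (early, ring B fragment), then furan ring (last); both are closed by C–O bond formation.

Assumption: catalogue compounds (racemic 3-methylbut-3-en-2-ol, the prenylstannane, the Ohira–Bestmann reagent, the phosphoramidite–olefin ligand) count as commercially available; the sense of induction in step 1 is assigned by analogy, and the ligand antipode is used if it proves opposite.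

## Route

Step 1
Reactants: 1 phloroglucinol (benzene-1,3,5-triol, 3 equiv); 2 racemic 3-methylbut-3-en-2-ol
Product: 3 (R)-2-(3-methylbut-3-en-2-yl)benzene-1,3,5-triol
Conditions: [Ir(cod)Cl]2 (3 mol %), (S)-binaphthol phosphoramidite carrying an N-dibenzo[b,f]azepine olefin arm (12 mol %), Zn(OTf)2 (10 mol %), 1,4-dioxane, 25 °C
Reagents that add atoms: none
Why: Proposed new method: Zn(OTf)2-assisted ionization of either enantiomer of 2 (the hydroxyl leaves as water) at monovalent iridium bound to the P,olefin ligand gives a single trivalent-iridium 1,2-dimethylallyl complex (enantioconvergent); the enol-like ring carbon of 1 attacks the methyl-bearing allyl terminus anti to iridium (the branched selectivity typical of iridium), the ligand-controlled face of attack sets (R), and tautomerization restores the arene, while excess 1 suppresses bis-allylation and O-allyl ethers re-ionize; the closest known reaction type is the iridium/(P,olefin)-catalysed Friedel–Crafts-type allylic substitution of indoles, naphthols and electron-rich phenols with racemic 1-arylallyl alcohols, and the new elements are the aliphatic 2-methyl-substituted allyl unit and phloroglucinol as the carbon nucleophile.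

Step 2
Reactants: 3 (R)-2-(3-methylbut-3-en-2-yl)benzene-1,3,5-triol
Product: 4 (R)-2-(3-methylbut-3-en-2-yl)-5-[(triisopropylsilyl)oxy]benzene-1,3-diol
Conditions: TIPSCl (1.05 equiv), imidazole (2.2 equiv), DMF, −20 to 0 °C
Reagents that add atoms: triisopropylsilyl chloride, CC(C)[Si](Cl)(C(C)C)C(C)C
Why: Silyl ether formation (substitution at silicon) under steric control: the hydroxyl para to the branched side chain is the only one without an ortho substituent, so the bulky silyl group goes there, and the stereocentre is not touched.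

Step 3
Reactants: 4 (R)-2-(3-methylbut-3-en-2-yl)-5-[(triisopropylsilyl)oxy]benzene-1,3-diol
Product: 5 (R)-4-iodo-2-(3-methylbut-3-en-2-yl)-5-[(triisopropylsilyl)oxy]benzene-1,3-diol
Conditions: NIS (1.0 equiv), MeCN/CH2Cl2, −40 °C, dark
Reagents that add atoms: N-iodosuccinimide, O=C1CCC(=O)N1I
Why: Electrophilic aromatic iodination: the two remaining ring C–H positions are equivalent, so mono-iodination gives one product, and at −40 °C the phloroglucinol ring reacts far faster than the 1,1-disubstituted alkene.

Step 4
Reactants: 6 3,5-dihydroxybenzaldehyde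
Product: 7 2-bromo-3,5-dihydroxybenzaldehyde
Conditions: NBS (1.0 equiv), MeCN, −20 to 0 °C
Reagents that add atoms: N-bromosuccinimide, O=C1CCC(=O)N1Br
Why: Electrophilic aromatic bromination, kinetically at position 2 (para to one hydroxyl, ortho to the other) and not at position 4, which lies between the hydroxyls and para to the formyl group.

Step 5
Reactants: 7 2-bromo-3,5-dihydroxybenzaldehyde; 8 tributyl(3-methylbut-2-en-1-yl)stannane
Product: 10 7-hydroxy-2,2-dimethylchroman-5-carbaldehyde, via prenylphenol 9 (not isolated)
Conditions: Pd(PPh3)4 (5 mol %), 1,4-dioxane, 100 °C; then p-TsOH·H2O (0.3 equiv), 80 °C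
Reagents that add atoms: none
Why: Stille coupling transfers the prenyl group through its unsubstituted carbon; acid then protonates the trisubstituted alkene and the only ortho hydroxyl closes the pyran ring by Markovnikov hydroalkoxylation (C–O bond), the other hydroxyl being para to the side chain.

Step 6
Reactants: 10 7-hydroxy-2,2-dimethylchroman-5-carbaldehyde
Product: 11 6-bromo-7-hydroxy-2,2-dimethylchroman-5-carbaldehyde
Conditions: NBS (1.0 equiv), MeCN/CH2Cl2, −20 to 0 °C, dark
Reagents that add atoms: N-bromosuccinimide, O=C1CCC(=O)N1Br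
Why: Electrophilic aromatic bromination at C6 (ortho to the free hydroxyl, para to the ring ether oxygen), following the pattern of 3,5-dioxygenated benzaldehydes, which halogenate ortho to the formyl group and not between the two oxygens.

Step 7
Reactants: 11 6-bromo-7-hydroxy-2,2-dimethylchroman-5-carbaldehyde; 8 tributyl(3-methylbut-2-en-1-yl)stannane
Product: 12 7-hydroxy-2,2-dimethyl-6-(3-methylbut-2-en-1-yl)chroman-5-carbaldehyde
Conditions: Pd(PPh3)4 (8 mol %), DMF, 100 °C; aqueous KF work-up
Reagents that add atoms: none
Why: Stille coupling with linear prenyl transfer; the neutral, acid-free conditions keep the new ortho-prenyl phenol from cyclizing to a second pyran ring.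

Step 8
Reactants: 12 7-hydroxy-2,2-dimethyl-6-(3-methylbut-2-en-1-yl)chroman-5-carbaldehyde
Product: 13 5-ethynyl-2,2-dimethyl-6-(3-methylbut-2-en-1-yl)chroman-7-ol
Conditions: dimethyl (1-diazo-2-oxopropyl)phosphonate (1.5 equiv), K2CO3 (3 equiv), MeOH, 0 to 25 °C
Reagents that add atoms: Ohira–Bestmann reagent, COP(=O)(OC)C(=[N+]=[N-])C(C)=O
Why: Seyferth–Gilbert homologation in the Ohira–Bestmann form: the diazophosphonate anion made in situ olefinates the aldehyde, and loss of N2 with 1,2-shift gives the terminal alkyne; carbonate base tolerates the phenol and the prenyl group.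

Step 9
Reactants: 5 (R)-4-iodo-2-(3-methylbut-3-en-2-yl)-5-[(triisopropylsilyl)oxy]benzene-1,3-diol; 13 5-ethynyl-2,2-dimethyl-6-(3-methylbut-2-en-1-yl)chroman-7-ol
Product: 16 (R)-2-[7-hydroxy-2,2-dimethyl-6-(3-methylbut-2-en-1-yl)chroman-5-yl]-7-(3-methylbut-3-en-2-yl)benzofuran-4,6-diol (target CNP0325834.1), via diarylalkyne 14 (not isolated), via silylated benzofuran 15 (not isolated)
Conditions: PdCl2(PPh3)2 (5 mol %), CuI (10 mol %), Et3N, DMF, 25 then 70 °C; after complete cyclization TBAF (1.2 equiv), AcOH (1.2 equiv), 0 °C
Reagents that add atoms: none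
Why: Sonogashira coupling followed by copper/amine-promoted 5-endo-dig hydroalkoxylation forms the O1–C2 bond of the furan ring; of the two oxygens ortho to the alkyne only the one next to the side chain is free (the other is silylated), which fixes the regiochemistry; fluoride then cleaves the silyl ether, and the stereocentre is not involved.

## Compound list

1 | phloroglucinol (benzene-1,3,5-triol) | Oc1cc(O)cc(O)c1 | starting material
2 | racemic 3-methylbut-3-en-2-ol | CC(O)C(C)=C | starting material
3 | (R)-2-(3-methylbut-3-en-2-yl)benzene-1,3,5-triol | C=C(C)[C@@H](C)c1c(O)cc(O)cc1O | intermediate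
4 | (R)-2-(3-methylbut-3-en-2-yl)-5-[(triisopropylsilyl)oxy]benzene-1,3-diol | C=C(C)[C@@H](C)c1c(O)cc(O[Si](C(C)C)(C(C)C)C(C)C)cc1O | intermediate
5 | (R)-4-iodo-2-(3-methylbut-3-en-2-yl)-5-[(triisopropylsilyl)oxy]benzene-1,3-diol | C=C(C)[C@@H](C)c1c(O)cc(O[Si](C(C)C)(C(C)C)C(C)C)c(I)c1O | intermediate
6 | 3,5-dihydroxybenzaldehyde | O=Cc1cc(O)cc(O)c1 | starting material
7 | 2-bromo-3,5-dihydroxybenzaldehyde | O=Cc1cc(O)cc(O)c1Br | intermediate
8 | tributyl(3-methylbut-2-en-1-yl)stannane | CCCC[Sn](CCCC)(CCCC)CC=C(C)C | starting material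
9 | 3,5-dihydroxy-2-(3-methylbut-2-en-1-yl)benzaldehyde | O=Cc1cc(O)cc(O)c1CC=C(C)C | intermediate
10 | 7-hydroxy-2,2-dimethylchroman-5-carbaldehyde | O=Cc1cc(O)cc2OC(C)(C)CCc12 | intermediate
11 | 6-bromo-7-hydroxy-2,2-dimethylchroman-5-carbaldehyde | O=Cc1c(Br)c(O)cc2OC(C)(C)CCc12 | intermediate
12 | 7-hydroxy-2,2-dimethyl-6-(3-methylbut-2-en-1-yl)chroman-5-carbaldehyde | O=Cc1c(CC=C(C)C)c(O)cc2OC(C)(C)CCc12 | intermediate
13 | 5-ethynyl-2,2-dimethyl-6-(3-methylbut-2-en-1-yl)chroman-7-ol | C#Cc1c(CC=C(C)C)c(O)cc2OC(C)(C)CCc12 | intermediate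
14 | (R)-4-{[7-hydroxy-2,2-dimethyl-6-(3-methylbut-2-en-1-yl)chroman-5-yl]ethynyl}-2-(3-methylbut-3-en-2-yl)-5-[(triisopropylsilyl)oxy]benzene-1,3-diol | C=C(C)[C@@H](C)c1c(O)cc(O[Si](C(C)C)(C(C)C)C(C)C)c(C#Cc2c(CC=C(C)C)c(O)cc3OC(C)(C)CCc23)c1O | intermediate
15 | (R)-2-[7-hydroxy-2,2-dimethyl-6-(3-methylbut-2-en-1-yl)chroman-5-yl]-7-(3-methylbut-3-en-2-yl)-4-[(triisopropylsilyl)oxy]benzofuran-6-ol | C=C(C)[C@@H](C)c1c(O)cc(O[Si](C(C)C)(C(C)C)C(C)C)c2cc(-c3c(CC=C(C)C)c(O)cc4OC(C)(C)CCc34)oc12 | intermediate
16 | (R)-2-[7-hydroxy-2,2-dimethyl-6-(3-methylbut-2-en-1-yl)chroman-5-yl]-7-(3-methylbut-3-en-2-yl)benzofuran-4,6-diol | C=C(C)[C@@H](C)c1c(O)cc(O)c2cc(-c3c(CC=C(C)C)c(O)cc4c3CCC(C)(C)O4)oc12 | target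

## Step count and risks

Total steps: 9. Longest linear sequence: 6 (steps 4 to 9, from 6); the ring A branch is steps 1 to 3.

**Step 1 (the proposed new reaction).** The 2-methyl-substituted aliphatic allyl unit may bind and ionize poorly at iridium. The linear (2-methylbut-2-enyl) isomer, O-allyl ethers or bis-allylation may compete. The Lewis acid could close the product to a dihydrobenzofuran. The sense of induction is only assigned by analogy. The fallback uses known chemistry only; it sets out from 1 and comes back at 3. Mitsunobu mono-etherification of 1 (4 equiv) with (E)-2-methylbut-2-en-1-ol (PPh3, DIAD, THF, 0 °C) gives 5-{[(E)-2-methylbut-2-en-1-yl]oxy}benzene-1,3-diol F1. Thermal aromatic Claisen rearrangement (N,N-diethylaniline, 150 °C) moves the allyl unit to either of the two equivalent ortho carbons with allylic inversion and gives racemic 2-(3-methylbut-3-en-2-yl)benzene-1,3,5-triol F2. Preparative chiral-phase chromatography then delivers the (R)-enantiomer 3, which continues with step 2.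

**Step 7 (Stille coupling at a bromide flanked by CHO and OH).** The coupling may be slow or give some reverse-prenyl product, and it depends on the C6 selectivity of the preceding bromination. The fallback sets out from 10 and comes back at 12, replacing cross-coupling by a sigmatropic route. O-alkylation of 10 with 3-chloro-3-methylbut-1-yne (K2CO3, KI, CuI cat., acetone, 60 °C) gives 2,2-dimethyl-7-[(2-methylbut-3-yn-2-yl)oxy]chroman-5-carbaldehyde F3. Semihydrogenation (H2, Pd/CaCO3 poisoned with Pb(OAc)2, quinoline, EtOAc) gives 2,2-dimethyl-7-[(2-methylbut-3-en-2-yl)oxy]chroman-5-carbaldehyde F4. Aromatic Claisen rearrangement (toluene, 120 °C) places the prenyl group at C6, the ortho position next to the formyl group and para to the ring ether oxygen, giving 12.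

**Step 9 (one-pot coupling, cyclization and desilylation).** The hindered diarylalkyne 14 may cyclize incompletely under the coupling conditions. Fluoride added too early would free the second ortho oxygen and scramble the regiochemistry. Alkyne homocoupling is also possible. The fallback sets out from 5 and 13 and comes back at 15, which is then isolated. Alkyne 13 is converted (CuI, aqueous NH3, EtOH) into the monovalent copper acetylide copper [7-hydroxy-2,2-dimethyl-6-(3-methylbut-2-en-1-yl)chroman-5-yl]acetylide F5. Heating F5 with 5 in pyridine at 110 °C (Castro–Stephens coupling, palladium-free) gives the benzofuran 15 directly, since coupling and C–O ring closure occur together at copper. Separate desilylation of purified 15 (TBAF, AcOH, THF, 0 °C) gives 16.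

## Further compounds

F1 | step 1 | 5-{[(E)-2-methylbut-2-en-1-yl]oxy}benzene-1,3-diol | C/C=C(\C)COc1cc(O)cc(O)c1
F2 | step 1 | racemic 2-(3-methylbut-3-en-2-yl)benzene-1,3,5-triol | C=C(C)C(C)c1c(O)cc(O)cc1O
F3 | step 7 | 2,2-dimethyl-7-[(2-methylbut-3-yn-2-yl)oxy]chroman-5-carbaldehyde | O=Cc1cc(OC(C)(C)C#C)cc2OC(C)(C)CCc12
F4 | step 7 | 2,2-dimethyl-7-[(2-methylbut-3-en-2-yl)oxy]chroman-5-carbaldehyde | O=Cc1cc(OC(C)(C)C=C)cc2OC(C)(C)CCc12
F5 | step 9 | copper [7-hydroxy-2,2-dimethyl-6-(3-methylbut-2-en-1-yl)chroman-5-yl]acetylide | [Cu]C#Cc1c(CC=C(C)C)c(O)cc2OC(C)(C)CCc12
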